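If two steps climb the same activation energy, as the first two below do, heat speeds them by one factor, and that equal case is the zero of your scale.

    substrate + coupling partner → target (k1 = 4130 L mol⁻¹ s⁻¹, Ea1 = 23.0 kJ mol⁻¹)
    substrate + 2 coupling partner → side product (k2 = 2.43 × 10⁵ L² mol⁻² s⁻¹, Ea2 = 23.0 kJ mol⁻¹)
    coupling partner + protic impurity → quenched reagent (k3 = 3530 L mol⁻¹ s⁻¹, Ea3 = 52.0 kJ mol⁻¹)
    2 substrate → homo dimer (k4 = 460 L mol⁻¹ s⁻¹, Ea4 = 56.0 kJ mol⁻¹)
    (constants at 100 °C)

common to all: substrate 0.50 mM; coupling partner 1.25 mM; protic impurity 0.150 mM; time 1.5 s

| run | temperature |
|---|---|
| red | 100 °C |
| violet | 85 °C |

- percent here means substrate units held: one homo dimer counts as two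
- a step written with two of one species runs at k times the square of its concentration and takes two of it each time
- at 100 °C the constants are as listed, elsewhere as the activation energies make them

* the flask that comes out highest in amount of target, in percent of the substrate charged, or "all alike" when all lie within 1.5 percentage points (red / violet / all alike)
* target at the end, in percent of the substrate charged, red
* target at the end, in percent of the substrate charged, violet

Take red first and watch the rates. At the start target forms at 2.58 mM s⁻¹ and side product at 0.190 mM s⁻¹, a ratio of 0.0736. Two things slow them. Falling substrate slows both by one factor, so it leaves their ratio alone. Falling partner does not. Suppose each substrate takes one partner and the impurity takes its own: partner then sinks from 1.25 mM to 0.600 mM. That multiplies the target rate by 0.480 and the side rate by the square, 0.230, so the ratio ends near 0.0353. For the whole run I take the middle amount of partner, 0.925 mM, and call the result the side ratio, the side product made per target (a selectivity factor):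

side ratio = second constant × middle partner ÷ first constant = 0.0544

I give violet the same side ratio, since cooling divides both constants by 1.36.

At middle partner, the first step alone takes substrate down at 3.82 s⁻¹ in red, which in my reckoning leaves 0.325% at the end, and 1.50% in violet. The dimer constant drops further on cooling, by 2.13, so I estimate:

dimer share = dimer constant × substrate charge ÷ substrate's fall: red 6.02%, violet 3.86%

target = (charge − leftover − dimer) ÷ (one + side ratio): red 88.8%, violet 89.8%

The gap of 0.93 percentage points is below the margin, so my call is all alike.

The forecast says all alike, with 88.9% for red and 89.4% for violet, holding that “the two effects nearly cancel”. Its violet stands lower than mine.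

Red ends at 89.3% and violet at 89.3%, so the answer is all alike, as the forecast said. Red holds 4.91% side product at the end, a reading of 0.0550 per target against the side ratio of 0.0544. The neighbour like red but with 3.1 mM of coupling partner has a middle partner of 2.78 mM and so a side ratio of 0.163. It ends with 13.7% side product on 84.7% target, which is 0.162 per target.

The constants used here were set for the occasion; the result is computed.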